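**Retrosynthetic overview**
1. Target 18 ← (6R,10S)-10-bromo-β-chamigrene 17 by anti, Markovnikov bromohydrin formation at C2=C3; this last step sets C2 and C3.
2. 17 ← spiro enedione 13: the C1=C2–C3=O enone is turned into the C2=C3 methyl alkene (1,4-reduction, enol triflate, methyl coupling), and the C7 ketone into the methylidene.
3. Key disconnection: ring B of 13 at C5–C6 and C3–C4, i.e. thioester 9 plus the vinyl group of tributyl(vinyl)stannane, joined in one flask by acyl–vinyl coupling, fluoride-triggered loss of a temporary ester on C6 and intramolecular Michael addition.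
4. Enabling feature: the oxygenated C7 of ring A next to the spiro carbon C6 (ketone now, methylidene later) and the C1=C2 unsaturation of the C1–C3 arm make C6 the central carbon of a planar dienolate that can reach the vinyl terminus only through a six-membered ring; the C10 bromide and C11 gem-dimethyl group of ring A decide the face.
5. Ring A is closed first (step 3, C6–C11 bond by bromonium capture, from the enantioselectively made bromolactone 2), ring B second (step 6).

Key step: step 6

Remark: spiro[5.5]undecane (chamigrene) numbering is used throughout (ring B C1–C5, spiro C6, ring A C7–C11), and the pseudoenantiomeric series of the cinchona catalyst in step 1 is chosen so that the (S)-bromide results.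

Step 1
Reactants: 1 5-methylhex-4-enoic acid
Product: 2 (5S)-5-bromo-6,6-dimethyloxan-2-one
Conditions: NBS (1.1 equiv), cinchona-derived amino-thiocarbamate catalyst (10 mol%), CHCl3/toluene, −60 °C
Reagents that add atoms: N-bromosuccinimide, O=C1CCC(=O)N1Br
Why: Catalytic enantioselective 6-endo bromolactonisation, in which the carboxylate opens the catalyst-bound bromonium ion at the tertiary carbon (Markovnikov) and the catalyst sets the C–Br stereocentre (future C10) as S; recrystallisation should raise the enantiomeric purity if needed.

Step 2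
Reactants: 2 (5S)-5-bromo-6,6-dimethyloxan-2-one; 3 2-(trimethylsilyl)ethyl acetate
Product: 4 2-(trimethylsilyl)ethyl [(5S)-5-bromo-2-hydroxy-6,6-dimethyloxan-2-yl]acetate
Conditions: LDA (2.1 equiv), 3 (2.1 equiv), THF, −78 °C; then 2, −78 °C; AcOH quench at −78 °C
Reagents that add atoms: none
Why: Claisen-type acylation of the ester enolate by the δ-lactone, kept cold and quenched cold so that the adduct stays as the six-membered lactol and the tertiary alkoxide is never free to displace the neighbouring bromide; the C–Br centre is untouched and the lactol carbon (anomeric mixture) is of no consequence.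

Step 3
Reactants: 4 2-(trimethylsilyl)ethyl [(5S)-5-bromo-2-hydroxy-6,6-dimethyloxan-2-yl]acetate
Product: 5 2-(trimethylsilyl)ethyl (3S)-3-bromo-2,2-dimethyl-6-oxocyclohexane-1-carboxylate
Conditions: TfOH (10 mol%), HFIP/CH2Cl2, −20 → 0 °C
Reagents that add atoms: none
Why: Acid ionises the tertiary C–O bond with anchimeric assistance by the neighbouring bromine, and the β-keto ester enol captures the bromonium ion at the tertiary carbon in a six-membered cation–enol cyclisation (bromonium-induced cation–olefin cyclisation with β-keto ester termination; C-alkylation is irreversible, O-alkylation only returns the enol ether), so the C10–Br bond is never broken and its S configuration is carried over.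

Step 4
Reactants: 6 prop-2-ynoic acid; 7 ethanethiol
Product: 8 S-ethyl prop-2-ynethioate
Conditions: DCC (1.05 equiv), CH2Cl2, −20 → 0 °C
Reagents that add atoms: none
Why: Carbodiimide-mediated thioesterification, run cold and without a nucleophilic catalyst so that the thiol acylates instead of adding to the alkyne; no stereocentre is involved.

Step 5
Reactants: 5 2-(trimethylsilyl)ethyl (3S)-3-bromo-2,2-dimethyl-6-oxocyclohexane-1-carboxylate; 8 S-ethyl prop-2-ynethioate
Product: 9 2-(trimethylsilyl)ethyl (3S)-3-bromo-1-[3-(ethylsulfanyl)-3-oxoprop-1-en-1-yl]-2,2-dimethyl-6-oxocyclohexane-1-carboxylate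
Conditions: Cs2CO3 (10 mol%), MeCN, 0 °C
Reagents that add atoms: none
Why: Michael addition of the β-keto ester to the sterically slim, highly electrophilic alkynoyl thioester forms the C6–C1 bond at the hindered carbon under weakly basic conditions; the new quaternary centre and the alkene geometry are allowed to form as mixtures because step 6 erases both.

Step 6
Reactants: 9 2-(trimethylsilyl)ethyl (3S)-3-bromo-1-[3-(ethylsulfanyl)-3-oxoprop-1-en-1-yl]-2,2-dimethyl-6-oxocyclohexane-1-carboxylate; 10 tributyl(vinyl)stannane
Product: 13 (6S,10S)-10-bromo-11,11-dimethylspiro[5.5]undec-1-ene-3,7-dione, via dienone ester 11 (not isolated), via dienone 12 (not isolated)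
Conditions: Pd2(dba)3 (2.5 mol%), tri(2-furyl)phosphine (20 mol%), copper(I) diphenylphosphinate (1.5 equiv), THF, 45 °C; then TBAF (1.5 equiv), THF, 0 °C → rt
Reagents that add atoms: none
Why: Copper-assisted oxidative addition of Pd(0) into the C(acyl)–S bond of 9, transmetallation with 10 and reductive elimination form the C3–C4 bond under base-free conditions (Liebeskind–Srogl ketone synthesis) and give the cross-conjugated divinyl ketone 11; fluoride then cleaves the 2-(trimethylsilyl)ethyl ester with loss of ethene and CO2, and the resulting C6 carbanion of 12, stabilised by the C7 ketone and vinylogously by the C3 ketone, adds to the vinyl terminus C5. The closest known reaction types are the thioester–organostannane ketone synthesis, the fluoride-induced dealkoxycarbonylation of β-keto esters and the double Michael ([5+1]) annulation of divinyl ketones with active methine compounds. Ring B closes in the 6-endo-trig mode, and because attack through C2, C8 or oxygen would need a four- or eight-membered ring, the regiochemistry of the ambident anion is fixed by ring size. C6 is the only new stereocentre and is set by ring A: the tether should deliver C5 axially to the face of the planar C6 that is anti to the pseudoaxial C11 methyl group, i.e. trans to the equatorial C10 bromide. The step is stereoconvergent, since both C6 epimers and both C1=C2 isomers of 9 pass through the same planar dienolate in which the C1–C2 bond can rotate, and the temporary ester and the vinyl unsaturation are both consumed in the same flask. The selectivity it needs, C- before O-attack and ring closure before 1,3-displacement of the C10 bromide, should be secured by the soft delocalised nucleophile and the fast intramolecular conjugate addition.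

Step 7
Reactants: 13 (6S,10S)-10-bromo-11,11-dimethylspiro[5.5]undec-1-ene-3,7-dione
Product: 15 (6S,10S)-10-bromo-11,11-dimethyl-7-oxospiro[5.5]undec-2-en-3-yl trifluoromethanesulfonate, via silyl enol ether 14 (not isolated)
Conditions: RhCl(PPh3)3 (2 mol%), Et3SiH (1.2 equiv), benzene, 50 °C; then CsF (2 equiv), PhNTf2 (1.3 equiv), DME, rt
Reagents that add atoms: N-phenylbis(trifluoromethanesulfonimide), O=S(=O)(N(c1ccccc1)S(=O)(=O)C(F)(F)F)C(F)(F)F
Why: Rhodium-catalysed 1,4-hydrosilylation of the enone (the hindered C7 ketone should be left alone) gives the C2=C3 silyl enol ether regiospecifically, and fluoride-mediated triflation of the released enolate fixes the double bond at C2=C3 (enol triflate synthesis); no stereocentre is affected.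

Step 8
Reactants: 15 (6S,10S)-10-bromo-11,11-dimethyl-7-oxospiro[5.5]undec-2-en-3-yl trifluoromethanesulfonate
Product: 16 (6S,10S)-10-bromo-3,11,11-trimethylspiro[5.5]undec-2-en-7-one
Conditions: MeZnCl (2 equiv), Pd(PPh3)4 (5 mol%), THF, 50 °C
Reagents that add atoms: methylzinc chloride, C[Zn]Cl
Why: Negishi coupling of the alkenyl triflate, chosen because the organozinc reagent tolerates the C7 ketone and Pd(PPh3)4 does not insert into the unactivated secondary C10–Br bond; the alkene stays at C2=C3.

Step 9
Reactants: 16 (6S,10S)-10-bromo-3,11,11-trimethylspiro[5.5]undec-2-en-7-one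
Product: 17 (6R,10S)-10-bromo-3,11,11-trimethyl-7-methylidenespiro[5.5]undec-2-ene
Conditions: Cp2TiMe2 (3 equiv), toluene, 70 °C, dark
Reagents that add atoms: dimethyltitanocene, C[Ti](C)(C1C=CC=C1)C1C=CC=C1
Why: Petasis methylenation through Cp2Ti=CH2 is a non-basic carbonyl olefination suited to the hindered C7 ketone next to the spiro centre, and it avoids a C8 enolate that could displace the C10 bromide by 1,3-elimination; the descriptor at C6 changes to R only through the priority change.

Step 10
Reactants: 17 (6R,10S)-10-bromo-3,11,11-trimethyl-7-methylidenespiro[5.5]undec-2-ene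
Product: 18 (2R,3R,6R,10S)-2,10-dibromo-3,11,11-trimethyl-7-methylidenespiro[5.5]undecan-3-ol
Conditions: NBS (1.05 equiv), THF/H2O (3:1), 0 °C
Reagents that add atoms: N-bromosuccinimide, O=C1CCC(=O)N1Br; water, O
Why: Bromohydrin formation at the more nucleophilic trisubstituted C2=C3 alkene (the methylidene is neopentylic and 1,1-disubstituted), in which the bromonium ion should form on the face anti to the axial C7 methylidene that shields the syn face, and water opens it anti at the tertiary C3, giving the trans (2R,3R) bromohydrin.

**Compound list**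
1 | 5-methylhex-4-enoic acid | CC(C)=CCCC(=O)O | starting material
2 | (5S)-5-bromo-6,6-dimethyloxan-2-one | O=C1CC[C@H](Br)C(C)(C)O1 | intermediate
3 | 2-(trimethylsilyl)ethyl acetate | CC(=O)OCC[Si](C)(C)C | starting material
4 | 2-(trimethylsilyl)ethyl [(5S)-5-bromo-2-hydroxy-6,6-dimethyloxan-2-yl]acetate (anomeric mixture, lactol form of the δ-hydroxy β-keto ester) | C[Si](C)(C)CCOC(=O)CC1(O)CC[C@H](Br)C(C)(C)O1 | intermediate
5 | 2-(trimethylsilyl)ethyl (3S)-3-bromo-2,2-dimethyl-6-oxocyclohexane-1-carboxylate (C1 epimers and enol in equilibrium) | C[Si](C)(C)CCOC(=O)C1C(=O)CC[C@H](Br)C1(C)C | intermediate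
6 | prop-2-ynoic acid | C#CC(=O)O | starting material
7 | ethanethiol | CCS | starting material
8 | S-ethyl prop-2-ynethioate | C#CC(=O)SCC | intermediate
9 | 2-(trimethylsilyl)ethyl (3S)-3-bromo-1-[3-(ethylsulfanyl)-3-oxoprop-1-en-1-yl]-2,2-dimethyl-6-oxocyclohexane-1-carboxylate (E/Z mixture, both C1 epimers) | C[Si](C)(C)CCOC(=O)C1(C=CC(=O)SCC)C(=O)CC[C@H](Br)C1(C)C | intermediate
10 | tributyl(vinyl)stannane | C=C[Sn](CCCC)(CCCC)CCCC | starting material
11 | 2-(trimethylsilyl)ethyl (3S)-3-bromo-2,2-dimethyl-6-oxo-1-(3-oxopenta-1,4-dien-1-yl)cyclohexane-1-carboxylate (E/Z mixture, both C1 epimers) | C[Si](C)(C)CCOC(=O)C1(C=CC(=O)C=C)C(=O)CC[C@H](Br)C1(C)C | intermediate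
12 | 1-[(3S)-3-bromo-2,2-dimethyl-6-oxocyclohexyl]penta-1,4-dien-3-one (present as its tetrabutylammonium dienolate) | C=CC(=O)C=CC1C(=O)CC[C@H](Br)C1(C)C | intermediate
13 | (6S,10S)-10-bromo-11,11-dimethylspiro[5.5]undec-1-ene-3,7-dione | O=C1CC[C@H](Br)C(C)(C)[C@@]12CCC(=O)C=C2 | intermediate
14 | (6S,10S)-10-bromo-11,11-dimethyl-3-(triethylsilyloxy)spiro[5.5]undec-2-en-7-one | O=C1CC[C@H](Br)C(C)(C)[C@@]12CCC(O[Si](CC)(CC)CC)=CC2 | intermediate
15 | (6S,10S)-10-bromo-11,11-dimethyl-7-oxospiro[5.5]undec-2-en-3-yl trifluoromethanesulfonate | O=C1CC[C@H](Br)C(C)(C)[C@@]12CCC(OS(=O)(=O)C(F)(F)F)=CC2 | intermediate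
16 | (6S,10S)-10-bromo-3,11,11-trimethylspiro[5.5]undec-2-en-7-one | O=C1CC[C@H](Br)C(C)(C)[C@@]12CCC(C)=CC2 | intermediate
17 | (6R,10S)-10-bromo-3,11,11-trimethyl-7-methylidenespiro[5.5]undec-2-ene (10-bromo-β-chamigrene) | C=C1CC[C@H](Br)C(C)(C)[C@@]12CCC(C)=CC2 | intermediate
18 | (2R,3R,6R,10S)-2,10-dibromo-3,11,11-trimethyl-7-methylidenespiro[5.5]undecan-3-ol | C=C1CC[C@H](Br)C(C)(C)[C@@]12CC[C@@](C)(O)[C@H](Br)C2 | target

**Step count and risks**
Total steps: 10. Longest linear sequence: 9 (steps 1, 2, 3, 5, 6, 7, 8, 9, 10; step 4 is a side branch).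

Step 6 (key step). What may go wrong: intermolecular conjugate addition and oligomerisation of the divinyl ketone may outrun ring closure, the dienolate may displace the C10 bromide in a 1,3-fashion, or facial selectivity at C6 may be incomplete. The fallback is a Robinson-type spiroannulation that sets out from 2 and comes back to the route at 13. Lactone 2 is acylated at −78 °C with lithiated N-tert-butylethanimine (LDA, THF) and the adduct is hydrolysed with aqueous oxalic acid to the lactol aldehyde [(5S)-5-bromo-2-hydroxy-6,6-dimethyloxan-2-yl]acetaldehyde F1. The acid-promoted bromonium carbocyclisation of step 3 (TfOH, HFIP) should then close ring A to the formyl ketone (3S)-3-bromo-2,2-dimethyl-6-oxocyclohexane-1-carbaldehyde F2. Michael addition of F2 to methyl vinyl ketone (Et3N, CH2Cl2, 0 °C) should give, by the same axial attack, (1R,3S)-3-bromo-2,2-dimethyl-6-oxo-1-(3-oxobutyl)cyclohexane-1-carbaldehyde F3, and aldol condensation (pyrrolidine, AcOH, benzene, 50 °C) closes ring B to 13.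

Step 10. What may go wrong: poor facial selectivity in bromonium formation and opening would give the (2S,3S) diastereomer, and the C7 methylidene may take part in the bromonium chemistry. The fallback replaces bromonium opening by methyl addition to an α-bromo ketone; it sets out from 13 and comes back at 18. 13 is hydrosilylated as in step 7 to 14, which is brominated with NBS (THF, −78 °C) and equilibrated (catalytic HBr, AcOH) to the equatorial bromide (2R,6S,10S)-2,10-dibromo-11,11-dimethylspiro[5.5]undecane-3,7-dione F4, the axial epimer being disfavoured by the syn-axial C7. Axial methylation of the unhindered C3 ketone with excess Me3Al (toluene, −78 → 0 °C) should give (2R,3R,6S,10S)-2,10-dibromo-3-hydroxy-3,11,11-trimethylspiro[5.5]undecan-7-one F5, and Petasis methylenation of the C7 ketone as in step 9 gives 18.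

Step 3. What may go wrong: after ionisation, elimination to an allylic bromide or O-alkylation to the cyclic enol ether may outcompete C–C bond formation, and the silylethyl ester may be cleaved by the acid. The fallback is the classical alkene-initiated bromonium cyclisation with resolution; it sets out from 1 and 3 and comes back at 5. Acid 1 is converted with carbonyldiimidazole into 1-(5-methylhex-4-enoyl)imidazole F6, which acylates the lithium enolate of 3 (THF, −78 °C) to give 2-(trimethylsilyl)ethyl 7-methyl-3-oxooct-6-enoate F7. Bromodiethylsulfonium bromopentachloroantimonate (MeNO2, −25 °C) should cyclise F7 to racemic 2-(trimethylsilyl)ethyl 3-bromo-2,2-dimethyl-6-oxocyclohexane-1-carboxylate F8, which is resolved by preparative chromatography on a chiral stationary phase to give 5.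

Further compounds
F1 | step 6 | [(5S)-5-bromo-2-hydroxy-6,6-dimethyloxan-2-yl]acetaldehyde | O=CCC1(O)CC[C@H](Br)C(C)(C)O1
F2 | step 6 | (3S)-3-bromo-2,2-dimethyl-6-oxocyclohexane-1-carbaldehyde | O=CC1C(=O)CC[C@H](Br)C1(C)C
F3 | step 6 | (1R,3S)-3-bromo-2,2-dimethyl-6-oxo-1-(3-oxobutyl)cyclohexane-1-carbaldehyde | O=C1CC[C@H](Br)C(C)(C)[C@@]1(C=O)CCC(C)=O
F4 | step 10 | (2R,6S,10S)-2,10-dibromo-11,11-dimethylspiro[5.5]undecane-3,7-dione | O=C1CC[C@H](Br)C(C)(C)[C@@]12CCC(=O)[C@H](Br)C2
F5 | step 10 | (2R,3R,6S,10S)-2,10-dibromo-3-hydroxy-3,11,11-trimethylspiro[5.5]undecan-7-one | O=C1CC[C@H](Br)C(C)(C)[C@@]12CC[C@@](C)(O)[C@H](Br)C2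
F6 | step 3 | 1-(5-methylhex-4-enoyl)imidazole | CC(C)=CCCC(=O)n1ccnc1
F7 | step 3 | 2-(trimethylsilyl)ethyl 7-methyl-3-oxooct-6-enoate | C[Si](C)(C)CCOC(=O)CC(=O)CCC=C(C)C
F8 | step 3 | racemic 2-(trimethylsilyl)ethyl 3-bromo-2,2-dimethyl-6-oxocyclohexane-1-carboxylate | C[Si](C)(C)CCOC(=O)C1C(=O)CCC(Br)C1(C)C
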